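**Plan**

- Cuts, in retrosynthetic order: (a) geranyl C1–C2 (ArO–CH2 | CH=C), giving an aryloxyacetic acid and an (E)-alkenyl iodide; (b) the O-4–CH2 bond on ring A; (c) ring A C-1–C(=O), giving an aryllithium and a Weinreb amide; (d) the alkenyl iodide back to a terminal alkyne.
- Forward order: D-tyrosine → (R)-hydroxy acid → silylated Weinreb amide; acylation of 2,4-bis(benzyloxy)phenyllithium; debenzylation; carboxymethylation of O-4 only (the 2-OH is locked in the hydrogen bond to the C=O); union with the C9 alkenyl iodide; desilylation.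
- Enabling feature: geranyl C1 is a CH2 bonded to the ether oxygen on C-4 of ring A (the 2-hydroxy-4-oxybenzoyl ring) and to the sp2 carbon C2. That oxygen stabilises a radical at C1, so C1 is delivered as ArO–CH2• from ArO–CH2–CO2H (CO2 as traceless activating group) and joined to C2 on nickel.
- Stereochemistry: C-2 (R) comes from D-tyrosine by diazotisation with retention and is carried as a TBS ether under non-enolising conditions. The (E) C2=C3 olefin of the chain comes from syn-methylalumination/iodinolysis and is retained in the coupling.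

Key step: step 11

Assumption: the single stereocentre (C-2 of the propan-1-one chain) reads as (R) from the SMILES and the chain olefin as (E); ring A is the 2-hydroxy-4-oxyphenyl ring, ring B the 4-hydroxyphenyl ring.

**Route**

Step 1
Reactants: 1 D-tyrosine
Product: 2 (R)-2-hydroxy-3-(4-hydroxyphenyl)propanoic acid
Conditions: NaNO2, 0.5 M aq H2SO4, 0 °C to rt
Reagents that add atoms: water, O
Why: Diazotisation/hydrolysis of the α-amino acid should replace NH2 by OH with net retention (double inversion through neighbouring-group participation of the carboxylate), so the (R) centre of D-tyrosine becomes the (R) carbinol.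

Step 2
Reactants: 2 (R)-2-hydroxy-3-(4-hydroxyphenyl)propanoic acid
Product: 3 (R)-2-hydroxy-3-(4-hydroxyphenyl)-N-methoxy-N-methylpropanamide
Conditions: MeNHOMe·HCl, EDC·HCl, HOBt, N-methylmorpholine, DMF, 0 °C to rt
Reagents that add atoms: N,O-dimethylhydroxylamine hydrochloride, CNOC.Cl
Why: Carbodiimide/HOBt amide coupling (Weinreb amide formation) should proceed with the amine outcompeting the two free hydroxyls, and an α-hydroxy acid has no oxazolone pathway, so the (R) centre is untouched.

Step 3
Reactants: 3 (R)-2-hydroxy-3-(4-hydroxyphenyl)-N-methoxy-N-methylpropanamide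
Product: 5 (R)-2-(tert-butyldimethylsilyloxy)-N-methoxy-N-methyl-3-[4-(triisopropylsilyloxy)phenyl]propanamide, via aryl TIPS ether 4 (not isolated)
Conditions: TIPSCl (1.05 equiv), imidazole, DMF, 0 °C to rt; then TBSCl (1.5 equiv), rt
Reagents that add atoms: triisopropylsilyl chloride, CC(C)[Si](Cl)(C(C)C)C(C)C; tert-butyldimethylsilyl chloride, CC(C)(C)[Si](C)(C)Cl
Why: Stepwise silylation should be selective because the hindered TIPS chloride reacts with the phenol far faster than with the secondary alcohol, which TBSCl then caps; this gives a base-stable aryl silyl ether and a fluoride-labile α-silyloxy amide.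

Step 4
Reactants: 6 4-bromobenzene-1,3-diol
Product: 7 2,4-bis(benzyloxy)-1-bromobenzene
Conditions: BnBr (2.2 equiv), K2CO3, DMF, rt
Reagents that add atoms: benzyl bromide, BrCc1ccccc1
Why: Williamson ether synthesis should benzylate both phenoxides while the aryl bromide stays inert.

Step 5
Reactants: 7 2,4-bis(benzyloxy)-1-bromobenzene; 5 (R)-2-(tert-butyldimethylsilyloxy)-N-methoxy-N-methyl-3-[4-(triisopropylsilyloxy)phenyl]propanamide
Product: 10 (R)-1-[2,4-bis(benzyloxy)phenyl]-2-(tert-butyldimethylsilyloxy)-3-[4-(triisopropylsilyloxy)phenyl]propan-1-one, via aryllithium 8 (not isolated), via lithium hemiaminal alkoxide 9 (not isolated)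
Conditions: 7 (1.4 equiv), n-BuLi (1.35 equiv), THF, −78 °C; then 5, −78 to −30 °C; aq NH4Cl
Reagents that add atoms: none
Why: Bromine–lithium exchange followed by Weinreb ketone synthesis should stop at the ketone because the N-methoxy chelate 9 holds the tetrahedral stage until the quench, and the α-silyloxy centre is not enolised at low temperature, so it keeps its (R) configuration.

Step 6
Reactants: 10 (R)-1-[2,4-bis(benzyloxy)phenyl]-2-(tert-butyldimethylsilyloxy)-3-[4-(triisopropylsilyloxy)phenyl]propan-1-one
Product: 11 (R)-2-(tert-butyldimethylsilyloxy)-1-(2,4-dihydroxyphenyl)-3-[4-(triisopropylsilyloxy)phenyl]propan-1-one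
Conditions: H2 (1 atm), 10% Pd/C, EtOAc, rt
Reagents that add atoms: none
Why: Catalytic hydrogenolysis should cleave both benzyl ethers while the silyl ethers and the electron-rich, hydrogen-bonded aryl ketone are stable under neutral conditions in EtOAc.

Step 7
Reactants: 11 (R)-2-(tert-butyldimethylsilyloxy)-1-(2,4-dihydroxyphenyl)-3-[4-(triisopropylsilyloxy)phenyl]propan-1-one
Product: 12 prop-2-en-1-yl 2-{4-[(2R)-2-(tert-butyldimethylsilyloxy)-3-(4-triisopropylsilyloxyphenyl)propanoyl]-3-hydroxyphenoxy}acetate
Conditions: allyl bromoacetate (1.1 equiv), K2CO3 (1.2 equiv), acetone, rt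
Reagents that add atoms: allyl bromoacetate, C=CCOC(=O)CBr
Why: Regioselective Williamson alkylation should occur only at O-4, because the 2-OH sits in a six-membered hydrogen bond to the ketone oxygen and is much less acidic and nucleophilic than the 4-OH.

Step 8
Reactants: 12 prop-2-en-1-yl 2-{4-[(2R)-2-(tert-butyldimethylsilyloxy)-3-(4-triisopropylsilyloxyphenyl)propanoyl]-3-hydroxyphenoxy}acetate
Product: 13 2-{4-[(2R)-2-(tert-butyldimethylsilyloxy)-3-(4-triisopropylsilyloxyphenyl)propanoyl]-3-hydroxyphenoxy}acetic acid
Conditions: Pd(PPh3)4 (5 mol%), morpholine, THF, rt; aq citric acid work-up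
Reagents that add atoms: none
Why: Tsuji–Trost deallylation should free the acid without hydroxide, since Pd(0) ionises the allyl ester and morpholine traps the π-allyl complex, so the silyl ethers and the epimerisable centre survive.

Step 9
Reactants: 14 5-bromo-2-methylpent-2-ene
Product: 15 6-methylhept-5-en-1-yne
Conditions: lithium acetylide–ethylenediamine complex, DMSO, 10 °C to rt
Reagents that add atoms: lithium acetylide ethylenediamine complex, [Li]C#C.NCCN
Why: SN2 alkylation of lithium acetylide by the primary bromide in DMSO should give the terminal alkyne, the trisubstituted alkene being inert.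

Step 10
Reactants: 15 6-methylhept-5-en-1-yne
Product: 17 (E)-1-iodo-2,6-dimethylhepta-1,5-diene, via alkenylalane 16 (not isolated)
Conditions: Me3Al (2 equiv), Cp2ZrCl2 (0.25 equiv), CH2Cl2, 0 °C to rt; then I2, THF, −30 to 0 °C
Reagents that add atoms: trimethylaluminium, C[Al](C)C; iodine, II
Why: Negishi zirconium-catalysed methylalumination should add Me and Al syn across the terminal alkyne with aluminium on the terminal carbon, and iodinolysis of the C–Al bond with retention then fixes the (E) trisubstituted olefin; the isolated alkene does not react.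

Step 11
Reactants: 13 2-{4-[(2R)-2-(tert-butyldimethylsilyloxy)-3-(4-triisopropylsilyloxyphenyl)propanoyl]-3-hydroxyphenoxy}acetic acid; 17 (E)-1-iodo-2,6-dimethylhepta-1,5-diene
Product: 18 (R)-2-(tert-butyldimethylsilyloxy)-1-{4-[(E)-3,7-dimethylocta-2,6-dienyloxy]-2-hydroxyphenyl}-3-[4-(triisopropylsilyloxy)phenyl]propan-1-one
Conditions: 17 (2 equiv), Ir[dF(CF3)ppy]2(dtbbpy)PF6 (1 mol%), NiCl2·glyme (5 mol%), dtbbpy (5 mol%), DBU (1.05 equiv), degassed DMSO, blue LEDs (450 nm), rt
Reagents that add atoms: none
Why: The DBU carboxylate of 13 should be oxidised by the photoexcited Ir(III) complex and lose CO2 to leave the radical ArO–CH2•, stabilised by the lone pair of the ether oxygen on C-4 of ring A; Ni(0) inserts into the C–I bond of 17 with retention, captures the radical, and the Ni(III)(alkenyl)(CH2OAr) species forms the O–CH2–CH= bond by reductive elimination, after which Ir(II) reduces Ni(I) and closes both cycles. The closest known reaction type is the iridium/nickel metallaphotoredox decarboxylative cross-coupling of α-oxy carboxylic acids with vinyl iodides. No ring is closed and no stereocentre is formed. The step needs retention of the (E) geometry, which is secured because oxidative addition and reductive elimination at the alkenyl carbon are stereoretentive and the unconjugated trisubstituted alkene is not sensitised by the photocatalyst. It also needs chemoselective one-electron oxidation, which the substrate secures by offering the carboxylate as the only readily oxidised site: the ring B phenol is capped as its TIPS ether, the 2-OH is tied into the hydrogen bond to the ketone with only one equivalent of base present, and the α-silyloxy ketone is not enolised under these near-neutral conditions, so C-2 stays (R).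

Step 12
Reactants: 18 (R)-2-(tert-butyldimethylsilyloxy)-1-{4-[(E)-3,7-dimethylocta-2,6-dienyloxy]-2-hydroxyphenyl}-3-[4-(triisopropylsilyloxy)phenyl]propan-1-one
Product: 19 (R)-1-{4-[(E)-3,7-dimethylocta-2,6-dienyloxy]-2-hydroxyphenyl}-2-hydroxy-3-(4-hydroxyphenyl)propan-1-one (CNP0159413.1)
Conditions: TBAF (3 equiv), AcOH (3 equiv), THF, 0 °C to rt
Reagents that add atoms: none
Why: Acetic-acid-buffered fluoride desilylation should remove the aryl TIPS and secondary TBS ethers without generating free alkoxide or phenoxide base, so the α-hydroxy ketone is not epimerised and the acid-sensitive geranyl aryl ether is left intact.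

**Compound list**

1 | D-tyrosine, (R)-2-amino-3-(4-hydroxyphenyl)propanoic acid | N[C@H](Cc1ccc(O)cc1)C(=O)O | starting material
2 | (R)-2-hydroxy-3-(4-hydroxyphenyl)propanoic acid | OC(=O)[C@H](O)Cc1ccc(O)cc1 | intermediate
3 | (R)-2-hydroxy-3-(4-hydroxyphenyl)-N-methoxy-N-methylpropanamide | CON(C)C(=O)[C@H](O)Cc1ccc(O)cc1 | intermediate
4 | (R)-2-hydroxy-N-methoxy-N-methyl-3-[4-(triisopropylsilyloxy)phenyl]propanamide (formed in situ) | CON(C)C(=O)[C@H](O)Cc1ccc(O[Si](C(C)C)(C(C)C)C(C)C)cc1 | intermediate
5 | (R)-2-(tert-butyldimethylsilyloxy)-N-methoxy-N-methyl-3-[4-(triisopropylsilyloxy)phenyl]propanamide | CON(C)C(=O)[C@H](O[Si](C)(C)C(C)(C)C)Cc1ccc(O[Si](C(C)C)(C(C)C)C(C)C)cc1 | intermediate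
6 | 4-bromobenzene-1,3-diol (4-bromoresorcinol) | Oc1ccc(Br)c(O)c1 | starting material
7 | 2,4-bis(benzyloxy)-1-bromobenzene | Brc1ccc(OCc2ccccc2)cc1OCc1ccccc1 | intermediate
8 | [2,4-bis(benzyloxy)phenyl]lithium (formed in situ) | [Li]c1ccc(OCc2ccccc2)cc1OCc1ccccc1 | intermediate
9 | lithium (2R)-1-[2,4-bis(benzyloxy)phenyl]-2-(tert-butyldimethylsilyloxy)-1-[methoxy(methyl)amino]-3-[4-(triisopropylsilyloxy)phenyl]propan-1-olate (tetrahedral adduct, C-1 configuration undefined, formed in situ) | CON(C)C(O[Li])([C@H](O[Si](C)(C)C(C)(C)C)Cc1ccc(O[Si](C(C)C)(C(C)C)C(C)C)cc1)c1ccc(OCc2ccccc2)cc1OCc1ccccc1 | intermediate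
10 | (R)-1-[2,4-bis(benzyloxy)phenyl]-2-(tert-butyldimethylsilyloxy)-3-[4-(triisopropylsilyloxy)phenyl]propan-1-one | O=C([C@H](O[Si](C)(C)C(C)(C)C)Cc1ccc(O[Si](C(C)C)(C(C)C)C(C)C)cc1)c1ccc(OCc2ccccc2)cc1OCc1ccccc1 | intermediate
11 | (R)-2-(tert-butyldimethylsilyloxy)-1-(2,4-dihydroxyphenyl)-3-[4-(triisopropylsilyloxy)phenyl]propan-1-one | O=C([C@H](O[Si](C)(C)C(C)(C)C)Cc1ccc(O[Si](C(C)C)(C(C)C)C(C)C)cc1)c1ccc(O)cc1O | intermediate
12 | prop-2-en-1-yl 2-{4-[(2R)-2-(tert-butyldimethylsilyloxy)-3-(4-triisopropylsilyloxyphenyl)propanoyl]-3-hydroxyphenoxy}acetate | C=CCOC(=O)COc1ccc(C(=O)[C@H](O[Si](C)(C)C(C)(C)C)Cc2ccc(O[Si](C(C)C)(C(C)C)C(C)C)cc2)c(O)c1 | intermediate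
13 | 2-{4-[(2R)-2-(tert-butyldimethylsilyloxy)-3-(4-triisopropylsilyloxyphenyl)propanoyl]-3-hydroxyphenoxy}acetic acid | OC(=O)COc1ccc(C(=O)[C@H](O[Si](C)(C)C(C)(C)C)Cc2ccc(O[Si](C(C)C)(C(C)C)C(C)C)cc2)c(O)c1 | intermediate
14 | 5-bromo-2-methylpent-2-ene | CC(C)=CCCBr | starting material
15 | 6-methylhept-5-en-1-yne | CC(C)=CCCC#C | intermediate
16 | (E)-(2,6-dimethylhepta-1,5-dien-1-yl)dimethylaluminium (formed in situ) | CC(C)=CCC/C(C)=C/[Al](C)C | intermediate
17 | (E)-1-iodo-2,6-dimethylhepta-1,5-diene | CC(C)=CCC/C(C)=C/I | intermediate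
18 | (R)-2-(tert-butyldimethylsilyloxy)-1-{4-[(E)-3,7-dimethylocta-2,6-dienyloxy]-2-hydroxyphenyl}-3-[4-(triisopropylsilyloxy)phenyl]propan-1-one | CC(C)=CCC/C(C)=C/COc1ccc(C(=O)[C@H](O[Si](C)(C)C(C)(C)C)Cc2ccc(O[Si](C(C)C)(C(C)C)C(C)C)cc2)c(O)c1 | intermediate
19 | (R)-1-{4-[(E)-3,7-dimethylocta-2,6-dienyloxy]-2-hydroxyphenyl}-2-hydroxy-3-(4-hydroxyphenyl)propan-1-one | CC(C)=CCC/C(C)=C/COc1ccc(C(=O)[C@H](O)Cc2ccc(O)cc2)c(O)c1 | target

**Step count and risks**

Total step count: 12. Longest linear sequence: 9 steps (steps 1, 2, 3, 5, 6, 7, 8, 11, 12).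

Steps most likely to fail:

1. Step 11. The excited iridium complex may be quenched by electron transfer from the free 2-hydroxyl (or its phenoxide), and the α-aryloxymethyl radical may pick up a hydrogen atom before nickel intercepts it (net protodecarboxylation); low-valent nickel may also ionise the newly formed allylic aryl ether. Fallback, same bond by a two-electron cross-coupling: setting out from diphenol 11, alkylation of O-4 with tributyl(iodomethyl)stannane (K2CO3, DMF, rt) should give tributyl({4-[(2R)-2-(tert-butyldimethylsilyloxy)-3-(4-triisopropylsilyloxyphenyl)propanoyl]-3-hydroxyphenoxy}methyl)stannane F1. Stille coupling of this α-oxygenated stannane with iodide 17 (Pd2(dba)3, tri(2-furyl)phosphine, CuI, NMP, 50 °C) should then transfer the ArO–CH2 group and come back to the route at 18.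

2. Step 5. Addition of the ortho-substituted aryllithium to the α-branched, silyloxy-shielded amide may be slow, leaving time for decomposition of the aryllithium (benzylic deprotonation or [1,2]-Wittig shift of the ortho benzyl ether) and for α-deprotonation of the amide. Fallback through the more electrophilic aldehyde oxidation level: setting out from amide 5, DIBAL-H (THF, −78 °C) should give (R)-2-(tert-butyldimethylsilyloxy)-3-[4-(triisopropylsilyloxy)phenyl]propanal F2. Addition of aryllithium 8 at −78 °C should give (2R)-1-[2,4-bis(benzyloxy)phenyl]-2-(tert-butyldimethylsilyloxy)-3-[4-(triisopropylsilyloxy)phenyl]propan-1-ol F3 as a mixture of carbinol epimers, which is inconsequential. Dess–Martin oxidation (NaHCO3, CH2Cl2, rt) should then return to the route at ketone 10.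

3. Step 1. Electrophilic C-nitrosation of the phenol ring by nitrous acid may compete with N-diazotisation, and direct capture of the diazonium by water would erode retention. Fallback by biocatalysis: setting out from 1, a D-amino acid oxidase with catalase (O2, pH 8 buffer) should give 4-hydroxyphenylpyruvic acid F4. An (R)-selective 2-hydroxy acid dehydrogenase (D-lactate dehydrogenase class) with NADH recycled by formate dehydrogenase/formate should then reduce the keto acid and come back to the route at 2.

**Further compounds**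

F1 | step 11 | tributyl({4-[(2R)-2-(tert-butyldimethylsilyloxy)-3-(4-triisopropylsilyloxyphenyl)propanoyl]-3-hydroxyphenoxy}methyl)stannane | CCCC[Sn](CCCC)(CCCC)COc1ccc(C(=O)[C@H](O[Si](C)(C)C(C)(C)C)Cc2ccc(O[Si](C(C)C)(C(C)C)C(C)C)cc2)c(O)c1
F2 | step 5 | (R)-2-(tert-butyldimethylsilyloxy)-3-[4-(triisopropylsilyloxy)phenyl]propanal | O=C[C@H](O[Si](C)(C)C(C)(C)C)Cc1ccc(O[Si](C(C)C)(C(C)C)C(C)C)cc1
F3 | step 5 | (2R)-1-[2,4-bis(benzyloxy)phenyl]-2-(tert-butyldimethylsilyloxy)-3-[4-(triisopropylsilyloxy)phenyl]propan-1-ol (both C-1 epimers) | OC([C@H](O[Si](C)(C)C(C)(C)C)Cc1ccc(O[Si](C(C)C)(C(C)C)C(C)C)cc1)c1ccc(OCc2ccccc2)cc1OCc1ccccc1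
F4 | step 1 | 4-hydroxyphenylpyruvic acid | OC(=O)C(=O)Cc1ccc(O)cc1
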